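**Plan**
- Retrosynthetic cuts, in order: the C9–O acyl bond; C11=C13 (back to a CH2–C12 ester); C4–C15 (the carbinol back to a C4 ketone, carried as a ketal); the C7–C8 bond of ring B; last C5–C6 and C9–C10 on ring A.
- Enabling feature: the oxygen-bearing C9 and the carboxyl carbon C12 stand in a 1,5-relationship (C9–C8–C7–C11–C12). This marks C7–C8 as a Michael bond: an acetyl group on C10 (C9, C8) can add through C8 to C7 of a but-2-ynoate chain (C6, C7≡C11, C12) hanging on C5 of ring A.
- Forward: ring A is bought as 3-methylcyclohexenone; conjugate addition/alkylation, ketalisation, alkyne carboxylation and ozonolysis give the keto ynoate; ring B closes by carbocyclisation; C9, C7 and C4 are then adjusted and the acrylic acid and ester are finished.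
- Stereochemistry: C10 from the chiral copper catalyst; C5 from trans alkylation of the enolate; C9 from α-face hydride addition next to the C10 methyl; C7 from hydrogen delivered by the 9β-hydroxyl; C4 from α-face epoxidation of the 4(15)-alkene; the acyl stereocentre from (S)-3-methylpentanoic acid.

Key step: step 5

Remark: bicyclic compounds carry eudesmane numbering (ring A = C1–C5 and C10, ring B = C5–C10, C14 on C10, C15 on C4, side chain C11–C13 on C7; "nor" marks a missing carbon; β is the face of the C10 methyl); the alkylation in step 1 is assumed to occur anti to the isopropenyl group.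

**Route**

Step 1
Reactants: 1 3-methylcyclohex-2-en-1-one; 2 isopropenylmagnesium bromide; 3 propargyl bromide
Product: 5 (2R,3S)-3-methyl-3-(prop-1-en-2-yl)-2-(prop-2-yn-1-yl)cyclohexan-1-one, via magnesium enolate 4 (not isolated)
Conditions: Cu(OTf)2 (cat.), chiral imidazolium NHC precursor (cat., enantiomer giving 3S), Et2O, −30 → 0 °C; then 3, DMPU, THF, 0 °C → rt
Reagents that add atoms: none
Why: Copper-catalysed asymmetric conjugate addition of the alkenyl Grignard reagent under chiral NHC control sets the quaternary centre (3S, the future C10), and the magnesium enolate is then alkylated (SN2) on the face anti to the pseudoaxial isopropenyl group, which should place the propargyl chain at C2 trans to isopropenyl and cis to methyl (2R, the future C5).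

Step 2
Reactants: 5 (2R,3S)-3-methyl-3-(prop-1-en-2-yl)-2-(prop-2-yn-1-yl)cyclohexan-1-one
Product: 6 (6R,7S)-7-methyl-7-(prop-1-en-2-yl)-6-(prop-2-yn-1-yl)-1,4-dioxaspiro[4.5]decane
Conditions: TMSOCH2CH2OTMS, TMSOTf (cat.), CH2Cl2, −78 → −20 °C; pyridine quench
Reagents that add atoms: 1,2-bis(trimethylsilyloxy)ethane C[Si](C)(C)OCCO[Si](C)(C)C
Why: Silyl-transfer ketalisation runs under aprotic, low-temperature conditions that should neither enolise C2 nor touch the alkene and alkyne, and it masks the only other carbonyl so that the later enolate can form at one site alone; no stereocentre is formed.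

Step 3
Reactants: 6 (6R,7S)-7-methyl-7-(prop-1-en-2-yl)-6-(prop-2-yn-1-yl)-1,4-dioxaspiro[4.5]decane
Product: 8 methyl 4-[(6R,7S)-7-methyl-7-(prop-1-en-2-yl)-1,4-dioxaspiro[4.5]decan-6-yl]but-2-ynoate, via lithium acetylide 7 (not isolated)
Conditions: n-BuLi, THF, −78 °C; ClCO2Me, −78 → 0 °C
Reagents that add atoms: methyl chloroformate COC(=O)Cl
Why: Deprotonation of the terminal alkyne and C-acylation of the lithium acetylide with a chloroformate is the standard entry to 2-ynoates (this adds C12), and the ketal and the isopropenyl group are inert to it.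

Step 4
Reactants: 8 methyl 4-[(6R,7S)-7-methyl-7-(prop-1-en-2-yl)-1,4-dioxaspiro[4.5]decan-6-yl]but-2-ynoate
Product: 10 methyl 4-[(6R,7S)-7-acetyl-7-methyl-1,4-dioxaspiro[4.5]decan-6-yl]but-2-ynoate, via ozonide 9 (not isolated)
Conditions: O3, CH2Cl2, −78 °C (Sudan red 7B end point); Me2S, −78 °C → rt
Reagents that add atoms: ozone [O-][O+]=O
Why: Ozonolysis with reductive work-up cleaves the electron-rich 1,1-disubstituted alkene far faster than the electron-poor conjugated alkyne, so the acetyl group (C9 and C8) is unveiled without touching the ynoate, and the dye end point guards against over-oxidation.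

Step 5
Reactants: 10 methyl 4-[(6R,7S)-7-acetyl-7-methyl-1,4-dioxaspiro[4.5]decan-6-yl]but-2-ynoate
Product: 12 methyl 4,4-ethylenedioxy-9-oxo-13,15-dinoreudesm-7-en-12-oate (5α-H), via exocyclic enoate 11 (not isolated)
Conditions: KOt-Bu (0.3 equiv), THF/t-BuOH, 0 °C → rt
Reagents that add atoms: none
Why: tert-Butoxide reversibly deprotonates the acetyl methyl group (C8), the only position that can give a ketone enolate because C10 is quaternary and C4 is a ketal, and the enolate carbon adds to the β-carbon (C7) of the tethered ynoate, after which tert-butanol protonates the vinyl anion and regenerates the base. The closest known reaction type is the base-mediated intramolecular Michael addition of a ketone enolate to an alkynoate (Conia-ene-type carbocyclisation). Ring B closes in the 6-exo-dig mode, with C7–C8 as the only new skeletal bond. No stereocentre is created, C5 and C10 are not acidic and stay as set, and the same base should then draw the β,γ-unsaturated ketone 11 through its dienolate into the ring-conjugated enone 12. The step needs attack by carbon at C7 rather than by enolate oxygen or at C11: the soft acceptor carbon and a hydrogen-bonded potassium enolate in an alcohol-containing medium favour C-alkylation, and attack at C11 would demand a seven-membered ring. Propargyl–allenyl isomerisation of the ynoate should not divert material, since the allenoate offers the same electrophilic C7 to the same enolate.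

Step 6
Reactants: 12 methyl 4,4-ethylenedioxy-9-oxo-13,15-dinoreudesm-7-en-12-oate
Product: 13 methyl 4,4-ethylenedioxy-9β-hydroxy-13,15-dinoreudesm-7-en-12-oate
Conditions: NaBH4, CeCl3·7H2O, MeOH, −78 → 0 °C
Reagents that add atoms: none
Why: Luche 1,2-reduction is selective for the enone carbonyl over the ester, and hydride should enter C9 along the axial trajectory on the α-face, away from the β-methyl on the adjacent C10, to give the equatorial 9β-alcohol.

Step 7
Reactants: 13 methyl 4,4-ethylenedioxy-9β-hydroxy-13,15-dinoreudesm-7-en-12-oate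
Product: 14 methyl 4,4-ethylenedioxy-9β-hydroxy-13,15-dinor-7βH-eudesman-12-oate (side chain 7α)
Conditions: H2 (1 atm), [Ir(cod)(PCy3)(py)]PF6 (cat.), CH2Cl2, 0 °C → rt
Reagents that add atoms: none
Why: In hydroxyl-directed homogeneous hydrogenation the cationic iridium centre binds the 9β-hydroxyl and should deliver both hydrogens to the β-face of the C7=C8 bond, so that H-7 becomes β and the acetate side chain α (axial, trans to the C10 methyl), against the steric preference for α-face addition.

Step 8
Reactants: 14 methyl 4,4-ethylenedioxy-9β-hydroxy-13,15-dinor-7βH-eudesman-12-oate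
Product: 15 methyl 9β-hydroxy-4-oxo-13,15-dinor-7βH-eudesman-12-oate
Conditions: 1 M HCl, THF, 0 °C → rt
Reagents that add atoms: water O
Why: Acid-catalysed ketal hydrolysis frees the C4 ketone under conditions mild enough to leave the methyl ester alone and brief enough that enolisation toward C5 should not set in.

Step 9
Reactants: 15 methyl 9β-hydroxy-4-oxo-13,15-dinor-7βH-eudesman-12-oate
Product: 16 methyl 9β-hydroxy-13-nor-7βH-eudesm-4(15)-en-12-oate
Conditions: Zn, CH2Br2, TiCl4, THF/CH2Cl2, 0 °C → rt
Reagents that add atoms: dibromomethane BrCBr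
Why: Takai–Lombardo methylenation with the geminal dimetallic methylene reagent is non-basic and ketone-selective, so the hindered C4 carbonyl should become the exocyclic alkene (C15) without epimerising C5 or attacking the ester, the free hydroxyl only consuming extra reagent.

Step 10
Reactants: 16 methyl 9β-hydroxy-13-nor-7βH-eudesm-4(15)-en-12-oate
Product: 17 methyl 4α,15-epoxy-9β-hydroxy-13-nor-7βH-eudesman-12-oate
Conditions: mCPBA, CH2Cl2, 0 °C
Reagents that add atoms: 3-chloroperbenzoic acid OOC(=O)c1cccc(Cl)c1
Why: Prilezhaev epoxidation should occur on the α-face of the exocyclic alkene because the axial C10 methyl is 1,3-diaxial to a β-face approach at C4, which places the epoxide oxygen α.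

Step 11
Reactants: 17 methyl 4α,15-epoxy-9β-hydroxy-13-nor-7βH-eudesman-12-oate
Product: 18 13-nor-7βH-eudesmane-4α,9β,12-triol
Conditions: LiAlH4, THF, 0 °C → reflux
Reagents that add atoms: none
Why: Hydride opens the spiro-epoxide by SN2 attack at the primary carbon C15, turning it into the 4β-methyl group and leaving the oxygen as the 4α tertiary alcohol with the configuration fixed in step 10, and the same reagent reduces the ester to the C12 primary alcohol.

Step 12
Reactants: 18 13-nor-7βH-eudesmane-4α,9β,12-triol
Product: 19 4α,9β-dihydroxy-13-nor-7βH-eudesman-12-al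
Conditions: TEMPO (cat.), PhI(OAc)2, CH2Cl2, rt
Reagents that add atoms: none
Why: Oxoammonium (TEMPO) oxidation is selective for the primary alcohol over the hindered secondary and the tertiary hydroxyl, and the aldehyde cannot close to a lactol because the 7α side chain and the 9β-hydroxyl are trans on ring B.

Step 13
Reactants: 19 4α,9β-dihydroxy-13-nor-7βH-eudesman-12-al
Product: 20 4α,9β-dihydroxy-7βH-eudesm-11(13)-en-12-al
Conditions: aq. CH2O, pyrrolidine (cat.), propionic acid (cat.), i-PrOH, 45 °C
Reagents that add atoms: formaldehyde C=O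
Why: Amine-catalysed Mannich condensation of the aldehyde with formaldehyde followed by elimination (organocatalytic α-methylenation) installs C13 as the 11(13)-methylene group under near-neutral conditions that tolerate both free hydroxyls.

Step 14
Reactants: 20 4α,9β-dihydroxy-7βH-eudesm-11(13)-en-12-al; 21 (S)-3-methylpentanoic acid
Product: 22 4α-hydroxy-9β-[(3S)-3-methylpentanoyloxy]-7βH-eudesm-11(13)-en-12-al
Conditions: 21, 2,4,6-trichlorobenzoyl chloride, Et3N, toluene, rt; then 20, DMAP, rt → 40 °C
Reagents that add atoms: none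
Why: Yamaguchi esterification through the mixed anhydride acylates the secondary 9β-hydroxyl while the tertiary 4α-hydroxyl is too hindered to react; C9 keeps its configuration because its C–O bond is untouched, and the acid cannot racemise because its stereocentre is β to the carbonyl.

Step 15
Reactants: 22 4α-hydroxy-9β-[(3S)-3-methylpentanoyloxy]-7βH-eudesm-11(13)-en-12-al
Product: 23 4α-hydroxy-9β-[(3S)-3-methylpentanoyloxy]-7βH-eudesm-11(13)-en-12-oic acid (CNP0471281.1)
Conditions: NaClO2, NaH2PO4, 2-methylbut-2-ene, t-BuOH/H2O, 0 °C → rt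
Reagents that add atoms: sodium chlorite [Na+].[O-]Cl=O
Why: Pinnick oxidation converts the α-substituted acrolein into the acrylic acid with chlorous acid while the scavenger alkene removes hypochlorous acid, and the ester, the tertiary alcohol and the 1,1-disubstituted alkene are not affected.

**Compound list**
1 | 3-methylcyclohex-2-en-1-one | CC1=CC(=O)CCC1 | starting material
2 | isopropenylmagnesium bromide | CC(=C)[Mg]Br | starting material
3 | propargyl bromide (3-bromoprop-1-yne) | C#CCBr | starting material
4 | bromomagnesium (S)-3-methyl-3-(prop-1-en-2-yl)cyclohex-1-en-1-olate | CC(=C)[C@@]1(C)CCCC(O[Mg]Br)=C1 | intermediate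
5 | (2R,3S)-3-methyl-3-(prop-1-en-2-yl)-2-(prop-2-yn-1-yl)cyclohexan-1-one | CC(=C)[C@@]1(C)CCCC(=O)[C@@H]1CC#C | intermediate
6 | (6R,7S)-7-methyl-7-(prop-1-en-2-yl)-6-(prop-2-yn-1-yl)-1,4-dioxaspiro[4.5]decane | CC(=C)[C@@]1(C)CCCC2(OCCO2)[C@@H]1CC#C | intermediate
7 | lithium acetylide of 6 | CC(=C)[C@@]1(C)CCCC2(OCCO2)[C@@H]1CC#C[Li] | intermediate
8 | methyl 4-[(6R,7S)-7-methyl-7-(prop-1-en-2-yl)-1,4-dioxaspiro[4.5]decan-6-yl]but-2-ynoate | CC(=C)[C@@]1(C)CCCC2(OCCO2)[C@@H]1CC#CC(=O)OC | intermediate
9 | methyl 4-[(6R,7S)-7-methyl-7-(3-methyl-1,2,4-trioxolan-3-yl)-1,4-dioxaspiro[4.5]decan-6-yl]but-2-ynoate (ozonide) | CC3(OCOO3)[C@@]1(C)CCCC2(OCCO2)[C@@H]1CC#CC(=O)OC | intermediate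
10 | methyl 4-[(6R,7S)-7-acetyl-7-methyl-1,4-dioxaspiro[4.5]decan-6-yl]but-2-ynoate | CC(=O)[C@@]1(C)CCCC2(OCCO2)[C@@H]1CC#CC(=O)OC | intermediate
11 | methyl 4,4-ethylenedioxy-9-oxo-13,15-dinoreudesm-7(11)-en-12-oate (5α-H, alkene geometry open) | COC(=O)C=C1CC(=O)[C@@]2(C)CCCC3(OCCO3)[C@@H]2C1 | intermediate
12 | methyl 4,4-ethylenedioxy-9-oxo-13,15-dinoreudesm-7-en-12-oate (5α-H) | COC(=O)CC1=CC(=O)[C@@]2(C)CCCC3(OCCO3)[C@@H]2C1 | intermediate
13 | methyl 4,4-ethylenedioxy-9β-hydroxy-13,15-dinoreudesm-7-en-12-oate | COC(=O)CC1=C[C@H](O)[C@@]2(C)CCCC3(OCCO3)[C@@H]2C1 | intermediate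
14 | methyl 4,4-ethylenedioxy-9β-hydroxy-13,15-dinor-7βH-eudesman-12-oate | COC(=O)C[C@H]1C[C@H](O)[C@@]2(C)CCCC3(OCCO3)[C@@H]2C1 | intermediate
15 | methyl 9β-hydroxy-4-oxo-13,15-dinor-7βH-eudesman-12-oate | COC(=O)C[C@H]1C[C@H](O)[C@@]2(C)CCCC(=O)[C@@H]2C1 | intermediate
16 | methyl 9β-hydroxy-13-nor-7βH-eudesm-4(15)-en-12-oate | COC(=O)C[C@H]1C[C@H](O)[C@@]2(C)CCCC(=C)[C@@H]2C1 | intermediate
17 | methyl 4α,15-epoxy-9β-hydroxy-13-nor-7βH-eudesman-12-oate | COC(=O)C[C@H]1C[C@H](O)[C@@]2(C)CCC[C@@]3(OC3)[C@@H]2C1 | intermediate
18 | 13-nor-7βH-eudesmane-4α,9β,12-triol | OCC[C@H]1C[C@H](O)[C@@]2(C)CCC[C@@](C)(O)[C@@H]2C1 | intermediate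
19 | 4α,9β-dihydroxy-13-nor-7βH-eudesman-12-al | O=CC[C@H]1C[C@H](O)[C@@]2(C)CCC[C@@](C)(O)[C@@H]2C1 | intermediate
20 | 4α,9β-dihydroxy-7βH-eudesm-11(13)-en-12-al | C=C(C=O)[C@H]1C[C@H](O)[C@@]2(C)CCC[C@@](C)(O)[C@@H]2C1 | intermediate
21 | (S)-3-methylpentanoic acid | CC[C@H](C)CC(=O)O | starting material
22 | 4α-hydroxy-9β-[(3S)-3-methylpentanoyloxy]-7βH-eudesm-11(13)-en-12-al | C=C(C=O)[C@H]1C[C@H](OC(=O)C[C@@H](C)CC)[C@@]2(C)CCC[C@@](C)(O)[C@@H]2C1 | intermediate
23 | 2-[(2R,4S,4aS,8R,8aR)-8-hydroxy-4a,8-dimethyl-4-{[(3S)-3-methylpentanoyl]oxy}decahydronaphthalen-2-yl]prop-2-enoic acid | C=C(C(=O)O)[C@H]1C[C@H](OC(=O)C[C@@H](C)CC)[C@@]2(C)CCC[C@@](C)(O)[C@@H]2C1 | target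

**Count and risks**
Total steps: 15. Longest linear sequence: 15 steps (1 → 23); acid 21 enters in step 14.

Step 1 is the most exposed. The conjugate addition of an alkenyl Grignard reagent may fall short in enantioselectivity. The hindered magnesium enolate may also exchange a proton with propargyl bromide or be attacked in the SN2′ sense (allene), and the electrophile may not distinguish the two enolate faces well enough. The fallback sets out from enolate 4, made as in step 1, and changes the electrophile and the way the alkyne is made. Enolate 4 is alkylated with 2,3-dibromopropene (allylic, not acidic, bulkier at the reacting carbon) to give (2R,3S)-2-(2-bromoprop-2-en-1-yl)-3-methyl-3-(prop-1-en-2-yl)cyclohexan-1-one F1. This is ketalised as in step 2 to (6R,7S)-6-(2-bromoprop-2-en-1-yl)-7-methyl-7-(prop-1-en-2-yl)-1,4-dioxaspiro[4.5]decane F2. LDA (3 equiv, THF, −78 → 0 °C) then removes HBr and leaves the acetylide 7, which is quenched with ClCO2Me, so the route is rejoined at 8. A minor C2 epimer would be separated at F1 and re-equilibrated with base for recycling.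

Step 7 carries the contra-steric stereocentre. Face selection may be insufficient because the open α-face competes with the hydroxyl-bound catalyst and the ester carbonyl may also bind the metal; the allylic alcohol may in addition isomerise to the saturated ketone. The fallback sets out from 13 and returns at 14. It replaces pure substrate direction by catalyst control: hydrogenation with Ru(OAc)2(BINAP) in MeOH under H2 pressure, a catalyst known to reduce cyclic allylic alcohols syn to the hydroxyl with strong enantiomer discrimination. The BINAP antipode matched to the substrate is chosen so that catalyst and hydroxyl both favour β-face delivery. No new compound arises.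

Step 5 may suffer from closure through the enolate oxygen, from intermolecular Michael addition of the product dienolate to unreacted ynoate, or from incomplete migration of the alkene. The fallback sets out from 10 and forms the same C7–C8 bond by cross-coupling, where only carbon can bond. Hydroiodination of the ynoate (NaI, AcOH, MeCN, rt) gives methyl (Z)-4-[(6R,7S)-7-acetyl-7-methyl-1,4-dioxaspiro[4.5]decan-6-yl]-3-iodobut-2-enoate F3. Palladium-catalysed intramolecular α-alkenylation of the methyl ketone (Pd(PPh3)4, Cs2CO3, THF, 60 °C) closes ring B to the exocyclic enoate 11. Brief treatment with DBU moves the alkene into the ring, and the route is rejoined at 12.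

**Further compounds**
F1 | step 1 | (2R,3S)-2-(2-bromoprop-2-en-1-yl)-3-methyl-3-(prop-1-en-2-yl)cyclohexan-1-one | CC(=C)[C@@]1(C)CCCC(=O)[C@@H]1CC(Br)=C
F2 | step 1 | (6R,7S)-6-(2-bromoprop-2-en-1-yl)-7-methyl-7-(prop-1-en-2-yl)-1,4-dioxaspiro[4.5]decane | CC(=C)[C@@]1(C)CCCC2(OCCO2)[C@@H]1CC(Br)=C
F3 | step 5 | methyl (Z)-4-[(6R,7S)-7-acetyl-7-methyl-1,4-dioxaspiro[4.5]decan-6-yl]-3-iodobut-2-enoate | CC(=O)[C@@]1(C)CCCC2(OCCO2)[C@@H]1C/C(I)=C/C(=O)OC
F0 | step 7 | none | none
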